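**Retrosynthetic overview**
1. Target 14 is the aryl ester of a 3,5-diformylorsellinic acid (ring A) with 4-chloro-3-methoxy-2,5,6-trimethylphenol (ring B). The two ring A aldehydes are removed first (late double formylation), then the ester C–O bond is cut into acid 10 and phenol 7.
2. The strategy rests on ring B: five neighbouring ring carbons carry O, CH3, O, CH3, CH3 in that order, which is the substitution of 2,4,5-trimethylcyclohexane-1,3-dione. The sixth carbon, the CH2 of the dione, is the only open position of the derived resorcinol and takes the chlorine.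
3. The dione is cut at the bond between its two adjacent CH(CH3) carbons (Michael) and at the bond between the CH2-flanked carbonyl and the CH(CH3) between the carbonyls (Claisen), giving pentan-3-one and methyl crotonate.
4. Ring order: ring B is closed first as a saturated six-membered ring (step 1) and aromatized in step 2. Ring A is bought as orsellinic acid.

Key step: step 1

Remark: the target is achiral; the three stereocentres of dione 4 form as a mixture and disappear on aromatization, and orsellinic acid is taken as a purchasable building block.

**Route**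

Step 1
Reactants: 1 pentan-3-one; 2 methyl (E)-but-2-enoate
Product: 4 2,4,5-trimethylcyclohexane-1,3-dione (mixture of stereoisomers), via methyl 3,4-dimethyl-5-oxoheptanoate 3 (not isolated)
Conditions: KOtBu (1.2 equiv), THF, 0 °C; 2 added slowly; then 65 °C; aq. HCl work-up
Reagents that add atoms: none
Why: KOtBu converts 1 into its potassium enolate, which adds to the β-carbon of 2 (Michael addition) to give keto ester 3 after proton transfer; the enolate on the other side of the ketone then attacks the ester carbonyl and expels methoxide (Claisen condensation), and deprotonation of the 2-methyl-1,3-dione formed pulls the sequence forward. The closest known reaction type is the one-pot Michael–Claisen [3+3] annulation of dialkyl ketones with acrylates or crotonates to cyclohexane-1,3-diones. The single ring closes in a 6-(enolendo)-exo-trig mode. The three methyl-bearing stereocentres arise without control and need none, since all become sp2 carbons in step 2. Only constitutional selectivity is required: the symmetric ketone offers one Michael regiochemistry, closure through the far α-carbon to a six-membered ring is preferred over the four-membered alternative through the near α-carbon, and slow addition of 2 to the preformed enolate should hold back γ-deprotonation and self-condensation of the crotonate.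

Step 2
Reactants: 4 2,4,5-trimethylcyclohexane-1,3-dione
Product: 5 2,4,5-trimethylbenzene-1,3-diol
Conditions: 10% Pd/C (cat.), triglyme, 200 °C, N2 sweep
Reagents that add atoms: none
Why: Catalytic dehydrogenation of a cyclohexane-1,3-dione to the resorcinol, driven by aromatization and by removal of hydrogen in the gas stream.

Step 3
Reactants: 5 2,4,5-trimethylbenzene-1,3-diol
Product: 6 4-chloro-2,5,6-trimethylbenzene-1,3-diol
Conditions: SO2Cl2 (1.0 equiv), Et2O, 0 °C, under N2
Reagents that add atoms: sulfuryl chloride, O=S(=O)(Cl)Cl
Why: Electrophilic aromatic chlorination at the only unsubstituted ring carbon, which is ortho to one hydroxyl and para to the other.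

Step 4
Reactants: 6 4-chloro-2,5,6-trimethylbenzene-1,3-diol
Product: 7 4-chloro-3-methoxy-2,5,6-trimethylphenol
Conditions: MeI (1.05 equiv), K2CO3 (1.0 equiv), acetone, rt
Reagents that add atoms: iodomethane, CI
Why: Williamson O-methylation with limiting base, in which the hydroxyl ortho to chlorine is the more acidic one and should be deprotonated and methylated in preference to the hydroxyl flanked by two methyl groups.

Step 5
Reactants: 8 orsellinic acid (2,4-dihydroxy-6-methylbenzoic acid)
Product: 9 benzyl 2,4-bis(benzyloxy)-6-methylbenzoate
Conditions: BnBr (3.3 equiv), K2CO3, DMF, rt to 60 °C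
Reagents that add atoms: benzyl bromide, BrCc1ccccc1
Why: Exhaustive SN2 benzylation of the carboxylate and both phenoxides; the carboxylate is alkylated first, which prevents decarboxylation of the acid on warming.

Step 6
Reactants: 9 benzyl 2,4-bis(benzyloxy)-6-methylbenzoate
Product: 10 2,4-bis(benzyloxy)-6-methylbenzoic acid
Conditions: KOH, DMSO–H2O, 90 °C; then aq. HCl
Reagents that add atoms: potassium hydroxide, [K+].[OH-]
Why: Saponification of a hindered benzoate under forcing conditions in a dipolar aprotic medium; the benzyl aryl ethers are inert to base.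

Step 7
Reactants: 10 2,4-bis(benzyloxy)-6-methylbenzoic acid; 7 4-chloro-3-methoxy-2,5,6-trimethylphenol
Product: 12 4-chloro-3-methoxy-2,5,6-trimethylphenyl 2,4-bis(benzyloxy)-6-methylbenzoate, via 2,4-bis(benzyloxy)-6-methylbenzoic trifluoroacetic anhydride 11 (not isolated)
Conditions: (CF3CO)2O, toluene, rt
Reagents that add atoms: none
Why: Trifluoroacetic anhydride-mediated esterification of a hindered acid, in which mixed anhydride 11 ionizes to an alkoxy-stabilized acylium ion small enough to be captured by the oxygen of the di-ortho-methylated phenol, while the fully substituted ring B allows no C-acylation.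

Step 8
Reactants: 12 4-chloro-3-methoxy-2,5,6-trimethylphenyl 2,4-bis(benzyloxy)-6-methylbenzoate
Product: 13 4-chloro-3-methoxy-2,5,6-trimethylphenyl 2,4-dihydroxy-6-methylbenzoate
Conditions: H2 (1 atm), 10% Pd/C, EtOAc, rt, stopped after uptake of two equivalents
Reagents that add atoms: none
Why: Hydrogenolysis of the two benzyl aryl ethers, which in neutral ethyl acetate without base should be much faster than reduction of the electron-rich, doubly ortho-substituted aryl chloride.

Step 9
Reactants: 13 4-chloro-3-methoxy-2,5,6-trimethylphenyl 2,4-dihydroxy-6-methylbenzoate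
Product: 14 4-chloro-3-methoxy-2,5,6-trimethylphenyl 3,5-diformyl-2,4-dihydroxy-6-methylbenzoate (target)
Conditions: (CH2)6N4 (excess), CF3CO2H, 90 °C; then aq. HCl, 60 °C
Reagents that add atoms: hexamethylenetetramine, C1N2CN3CN1CN(C2)C3; water, O
Why: Exhaustive Duff formylation, in which both open positions of ring A are ortho to a phenolic hydroxyl, ring B has no free carbon, and the doubly hindered aryl ester should withstand the acidic hydrolysis that releases the aldehydes.

**Compound list**
1 | pentan-3-one | CCC(=O)CC | starting material
2 | methyl (E)-but-2-enoate | C/C=C/C(=O)OC | starting material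
3 | methyl 3,4-dimethyl-5-oxoheptanoate (mixture of diastereomers) | CCC(=O)C(C)C(C)CC(=O)OC | intermediate
4 | 2,4,5-trimethylcyclohexane-1,3-dione (mixture of stereoisomers) | CC1CC(=O)C(C)C(=O)C1C | intermediate
5 | 2,4,5-trimethylbenzene-1,3-diol | Cc1cc(O)c(C)c(O)c1C | intermediate
6 | 4-chloro-2,5,6-trimethylbenzene-1,3-diol | Cc1c(C)c(Cl)c(O)c(C)c1O | intermediate
7 | 4-chloro-3-methoxy-2,5,6-trimethylphenol | COc1c(C)c(O)c(C)c(C)c1Cl | intermediate
8 | orsellinic acid (2,4-dihydroxy-6-methylbenzoic acid) | Cc1cc(O)cc(O)c1C(=O)O | starting material
9 | benzyl 2,4-bis(benzyloxy)-6-methylbenzoate | Cc1cc(OCc2ccccc2)cc(OCc2ccccc2)c1C(=O)OCc1ccccc1 | intermediate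
10 | 2,4-bis(benzyloxy)-6-methylbenzoic acid | Cc1cc(OCc2ccccc2)cc(OCc2ccccc2)c1C(=O)O | intermediate
11 | 2,4-bis(benzyloxy)-6-methylbenzoic trifluoroacetic anhydride | Cc1cc(OCc2ccccc2)cc(OCc2ccccc2)c1C(=O)OC(=O)C(F)(F)F | intermediate
12 | 4-chloro-3-methoxy-2,5,6-trimethylphenyl 2,4-bis(benzyloxy)-6-methylbenzoate | COc1c(C)c(OC(=O)c2c(C)cc(OCc3ccccc3)cc2OCc2ccccc2)c(C)c(C)c1Cl | intermediate
13 | 4-chloro-3-methoxy-2,5,6-trimethylphenyl 2,4-dihydroxy-6-methylbenzoate | COc1c(C)c(OC(=O)c2c(C)cc(O)cc2O)c(C)c(C)c1Cl | intermediate
14 | 4-chloro-3-methoxy-2,5,6-trimethylphenyl 3,5-diformyl-2,4-dihydroxy-6-methylbenzoate | COc1c(C)c(OC(=O)c2c(C)c(C=O)c(O)c(C=O)c2O)c(C)c(C)c1Cl | target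

**Step count**
Total steps: 9. Longest linear sequence: 7 steps (steps 1, 2, 3, 4, 7, 8, 9).

**Steps most likely to fail**

Step 9. The second formylation may stall, because the ring is already deactivated by the ester and the first aldehyde, and prolonged hot acid may begin to cleave the ester. The fallback sets out from 13 and replaces direct formylation by halogenation, cross-coupling and oxidative cleavage.
- NBS (2.1 equiv) in MeCN at 0 °C to rt should brominate both open positions of ring A and give 4-chloro-3-methoxy-2,5,6-trimethylphenyl 3,5-dibromo-2,4-dihydroxy-6-methylbenzoate F1.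
- Double Stille coupling with Bu3Sn(CH=CH2) and Pd(PPh3)4 in toluene at 100 °C should give 4-chloro-3-methoxy-2,5,6-trimethylphenyl 3,5-diethenyl-2,4-dihydroxy-6-methylbenzoate F2. The hindered, electron-rich aryl chloride of ring B should be far slower in oxidative addition than the two bromides.
- Lemieux–Johnson cleavage (OsO4 cat., NaIO4, 2,6-lutidine, dioxane–H2O) of both vinyl groups comes back to the route at 14.

Step 4. The two hydroxyls may be discriminated poorly, since their acidities differ by little and both are di-ortho-substituted, and methylation may run on to the diether. The fallback sets out from 4 and fixes the position of the methoxy group before the ring is aromatic.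
- MeOH with cat. TsOH at reflux should form the vinylogous ester at the less hindered carbonyl (the one next to the ring CH2), giving 3-methoxy-2,5,6-trimethylcyclohex-2-en-1-one F3 after separation from the minor isomer.
- Kinetic α'-deprotonation with LiN(iPr)2 in THF at −78 °C and trapping with PhSeBr should give 3-methoxy-2,5,6-trimethyl-6-(phenylselanyl)cyclohex-2-en-1-one F4.
- Oxidation with H2O2 and pyridine in CH2Cl2 should bring about syn-elimination and tautomerization to 3-methoxy-2,5,6-trimethylphenol F5.
- Chlorination of F5 at its single free position (SO2Cl2, Et2O, 0 °C) comes back to the route at 7, so that steps 2 to 4 are bypassed.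

Step 1. The alkoxide may deprotonate the crotonate at its γ-position and set off self-condensation of the ester, the ketone may undergo aldol self-condensation, or the Claisen closure may stay incomplete. The fallback sets out from 1 and builds the same ring by the malonate route.
- Aldol addition to acetaldehyde (LiN(iPr)2, THF, −78 °C) should give 5-hydroxy-4-methylhexan-3-one F6.
- Dehydration with cat. TsOH in refluxing toluene should give (E)-4-methylhex-4-en-3-one F7.
- Diethyl malonate with NaOEt in refluxing EtOH should add in conjugate fashion to give diethyl 2-(3-methyl-4-oxohexan-2-yl)propanedioate F8, which should close in the same flask by Claisen condensation through the ethyl ketone CH2 to ethyl 2,3,5-trimethyl-4,6-dioxocyclohexane-1-carboxylate F9.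
- Hydrolysis with aq. KOH, acidification with HCl and heating should decarboxylate F9 and come back to the route at 4.

**Further compounds**
F1 | step 9 | 4-chloro-3-methoxy-2,5,6-trimethylphenyl 3,5-dibromo-2,4-dihydroxy-6-methylbenzoate | COc1c(C)c(OC(=O)c2c(C)c(Br)c(O)c(Br)c2O)c(C)c(C)c1Cl
F2 | step 9 | 4-chloro-3-methoxy-2,5,6-trimethylphenyl 3,5-diethenyl-2,4-dihydroxy-6-methylbenzoate | COc1c(C)c(OC(=O)c2c(C)c(C=C)c(O)c(C=C)c2O)c(C)c(C)c1Cl
F3 | step 4 | 3-methoxy-2,5,6-trimethylcyclohex-2-en-1-one | COC1=C(C)C(=O)C(C)C(C)C1
F4 | step 4 | 3-methoxy-2,5,6-trimethyl-6-(phenylselanyl)cyclohex-2-en-1-one | COC1=C(C)C(=O)C(C)([Se]c2ccccc2)C(C)C1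
F5 | step 4 | 3-methoxy-2,5,6-trimethylphenol | COc1cc(C)c(C)c(O)c1C
F6 | step 1 | 5-hydroxy-4-methylhexan-3-one | CCC(=O)C(C)C(C)O
F7 | step 1 | (E)-4-methylhex-4-en-3-one | CCC(=O)/C(C)=C/C
F8 | step 1 | diethyl 2-(3-methyl-4-oxohexan-2-yl)propanedioate | CCOC(=O)C(C(C)C(C)C(=O)CC)C(=O)OCC
F9 | step 1 | ethyl 2,3,5-trimethyl-4,6-dioxocyclohexane-1-carboxylate | CCOC(=O)C1C(C)C(C)C(=O)C(C)C1=O
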